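**Retrosynthetic overview**
1. Target 18 ⇒ (S)-2-aryl glycidic ester 12 + triacetic acid lactone 13. One flask: C-acylation, Claisen aromatisation (ring A), then phenoxide opening of the epoxide (ring C).
2. Epoxide 12 ⇒ (S)-diol 10 ⇒ 2-aryl acrylate 9, by enantioselective permanganate dihydroxylation; this sets the only stereocentre.
3. Acrylate 9 ⇒ aryl bromide 5 + methyl 2-bromoacrylate 6 (Negishi coupling); 5 ⇒ 1,3-dimethoxybenzene 1 + prenyl bromide 2.
4. Ring order: ring B is bought; rings A and C are formed together in the last step.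

Assumption: the stereocentre in the target SMILES is (S) by CIP analysis; the antipode of the chiral phase-transfer catalyst in step 4 that gives the (S)-diol is used, its sense being confirmed on the first batch.

**Step 1**
Reactants: 1 1,3-dimethoxybenzene; 2 prenyl bromide (1-bromo-3-methylbut-2-ene)
Product: 4 1,3-dimethoxy-2-(3-methylbut-2-en-1-yl)benzene, via 2,6-dimethoxyphenyllithium 3 (not isolated)
Conditions: n-BuLi, THF, 0 °C to rt; then 2, 0 °C to rt
Reagents that add atoms: none
Why: Directed ortho-metalation at the position flanked by both methoxy groups, then SN2 alkylation of the aryllithium with the allylic bromide.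

**Step 2**
Reactants: 4 1,3-dimethoxy-2-(3-methylbut-2-en-1-yl)benzene
Product: 5 1-bromo-2,4-dimethoxy-3-(3-methylbut-2-en-1-yl)benzene
Conditions: NBS (1.0 equiv), MeCN, −20 to 0 °C, dark
Reagents that add atoms: N-bromosuccinimide, O=C1CCC(=O)N1Br
Why: Electrophilic aromatic bromination para to one methoxy and ortho to the other (the two open activated positions are equivalent), expected to outrun reaction at the isolated trisubstituted alkene in dry MeCN at low temperature.

**Step 3**
Reactants: 5 1-bromo-2,4-dimethoxy-3-(3-methylbut-2-en-1-yl)benzene; 6 methyl 2-bromoacrylate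
Product: 9 methyl 2-[2,4-dimethoxy-3-(3-methylbut-2-en-1-yl)phenyl]prop-2-enoate, via aryllithium 7 (not isolated), via arylzinc chloride 8 (not isolated)
Conditions: n-BuLi, THF, −78 °C; ZnCl2, −78 °C to rt; then 6, Pd(PPh3)4 (3 mol %), rt
Reagents that add atoms: none
Why: Bromine–lithium exchange and transmetalation to zinc, then Negishi cross-coupling of the arylzinc with the vinylic bromide to give the 1,1-disubstituted acrylate directly.

**Step 4**
Reactants: 9 methyl 2-[2,4-dimethoxy-3-(3-methylbut-2-en-1-yl)phenyl]prop-2-enoate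
Product: 10 methyl (2S)-2-[2,4-dimethoxy-3-(3-methylbut-2-en-1-yl)phenyl]-2,3-dihydroxypropanoate
Conditions: KMnO4 (1.3 equiv), chiral dicationic bisguanidinium dichloride phase-transfer catalyst (2–5 mol %), t-BuOMe, −60 °C; aqueous work-up, Celite filtration
Reagents that add atoms: potassium permanganate, [K+].[O-][Mn](=O)(=O)=O
Why: Ion-pair phase-transfer asymmetric permanganate syn-dihydroxylation of an α-aryl acrylate, in which permanganate held in the chiral bisguanidinium ion pair adds by [3+2] cycloaddition to one face of the conjugated, electron-poor alkene (attacked in preference to the isolated prenyl alkene) and thereby sets C-2 as S.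

**Step 5**
Reactants: 10 methyl (2S)-2-[2,4-dimethoxy-3-(3-methylbut-2-en-1-yl)phenyl]-2,3-dihydroxypropanoate
Product: 12 methyl (2S)-2-[2,4-dimethoxy-3-(3-methylbut-2-en-1-yl)phenyl]oxirane-2-carboxylate, via tosylate 11 (not isolated)
Conditions: TsCl, Et3N, DMAP (cat.), CH2Cl2, 0 °C; then K2CO3, MeOH, 0 °C to rt
Reagents that add atoms: none
Why: Selective sulfonylation of the primary hydroxyl, then intramolecular Williamson (3-exo-tet) closure by the tertiary alkoxide; no bond to the stereocentre is broken, so it stays S.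

**Step 6**
Reactants: 12 methyl (2S)-2-[2,4-dimethoxy-3-(3-methylbut-2-en-1-yl)phenyl]oxirane-2-carboxylate; 13 triacetic acid lactone (4-hydroxy-6-methyl-2H-pyran-2-one)
Product: 18 (3S)-3-[2,4-dimethoxy-3-(3-methylbut-2-en-1-yl)phenyl]-3,5,7-trihydroxy-2,3-dihydro-4H-chromen-4-one, via pyrone dianion 14 (not isolated), via acylpyrone 15 (not isolated), via triketo ester 16 (not isolated), via acylphloroglucinol epoxide 17 (not isolated)
Conditions: 13 (2.1 equiv), LiN(i-Pr)2 (commercial solution, 4.4 equiv), THF, −78 to 0 °C; 12, −78 to −20 °C; then MeOH, Mg(OMe)2 (8 equiv), rt to 50 °C; cold dilute aq. HCl to pH 5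
Reagents that add atoms: none
Why: Proposed new method: the 6-methyl dianion of the pyrone is C-acylated by the non-enolisable ester (Claisen-type acylation), methoxide then opens the pyrone to the 3,5,7-triketo ester, a magnesium-templated intramolecular Claisen condensation with aromatisation gives the 2-acylphloroglucinol (ring A), and an ortho phenoxide attacks the primary epoxide carbon in a 6-endo-tet SN2 opening (ring C; the 5-exo alternative would need SN2 at a fully substituted carbon), so both rings close in one flask while C-3, none of whose bonds is broken, stays S; the closest known chemistry is the biomimetic polyketide conversion of 6-(2-oxoalkyl)-4-hydroxy-2-pyrones into acylphloroglucinols with Mg(OMe)2 and the phenoxide opening of 2'-hydroxyaryl oxiranyl ketones to 3-hydroxychroman-4-ones.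

**Compound list**
1 | 1,3-dimethoxybenzene | COc1cccc(OC)c1 | starting material
2 | prenyl bromide (1-bromo-3-methylbut-2-ene) | CC(C)=CCBr | starting material
3 | 2,6-dimethoxyphenyllithium | COc1cccc(OC)c1[Li] | intermediate
4 | 1,3-dimethoxy-2-(3-methylbut-2-en-1-yl)benzene | COc1cccc(OC)c1CC=C(C)C | intermediate
5 | 1-bromo-2,4-dimethoxy-3-(3-methylbut-2-en-1-yl)benzene | COc1ccc(Br)c(OC)c1CC=C(C)C | intermediate
6 | methyl 2-bromoacrylate | COC(=O)C(Br)=C | starting material
7 | [2,4-dimethoxy-3-(3-methylbut-2-en-1-yl)phenyl]lithium | COc1ccc([Li])c(OC)c1CC=C(C)C | intermediate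
8 | [2,4-dimethoxy-3-(3-methylbut-2-en-1-yl)phenyl]zinc chloride | COc1ccc([Zn]Cl)c(OC)c1CC=C(C)C | intermediate
9 | methyl 2-[2,4-dimethoxy-3-(3-methylbut-2-en-1-yl)phenyl]prop-2-enoate | COC(=O)C(=C)c1ccc(OC)c(CC=C(C)C)c1OC | intermediate
10 | methyl (2S)-2-[2,4-dimethoxy-3-(3-methylbut-2-en-1-yl)phenyl]-2,3-dihydroxypropanoate | COc1ccc([C@](O)(CO)C(=O)OC)c(OC)c1CC=C(C)C | intermediate
11 | methyl (2S)-2-[2,4-dimethoxy-3-(3-methylbut-2-en-1-yl)phenyl]-2-hydroxy-3-(4-methylbenzenesulfonyloxy)propanoate | COc1ccc([C@](O)(COS(=O)(=O)c2ccc(C)cc2)C(=O)OC)c(OC)c1CC=C(C)C | intermediate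
12 | methyl (2S)-2-[2,4-dimethoxy-3-(3-methylbut-2-en-1-yl)phenyl]oxirane-2-carboxylate | COc1ccc([C@]2(CO2)C(=O)OC)c(OC)c1CC=C(C)C | intermediate
13 | triacetic acid lactone (4-hydroxy-6-methyl-2H-pyran-2-one) | CC1=CC(O)=CC(=O)O1 | starting material
14 | dilithium dianion of 13 (4-lithiooxy-6-lithiomethyl-2H-pyran-2-one) | [Li]CC1=CC(O[Li])=CC(=O)O1 | intermediate
15 | 6-{2-[(2S)-2-[2,4-dimethoxy-3-(3-methylbut-2-en-1-yl)phenyl]oxiran-2-yl]-2-oxoethyl}-4-hydroxy-2H-pyran-2-one (present as its lithium salt) | COc1ccc([C@]2(CO2)C(=O)CC3=CC(O)=CC(=O)O3)c(OC)c1CC=C(C)C | intermediate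
16 | methyl 7-[(2S)-2-[2,4-dimethoxy-3-(3-methylbut-2-en-1-yl)phenyl]oxiran-2-yl]-3,5,7-trioxoheptanoate (present as its magnesium enolate) | COc1ccc([C@]2(CO2)C(=O)CC(=O)CC(=O)CC(=O)OC)c(OC)c1CC=C(C)C | intermediate
17 | [(2S)-2-[2,4-dimethoxy-3-(3-methylbut-2-en-1-yl)phenyl]oxiran-2-yl](2,4,6-trihydroxyphenyl)methanone (present as its magnesium phenoxide) | COc1ccc([C@]2(CO2)C(=O)c3c(O)cc(O)cc3O)c(OC)c1CC=C(C)C | intermediate
18 | (3S)-3-[2,4-dimethoxy-3-(3-methylbut-2-en-1-yl)phenyl]-3,5,7-trihydroxy-2,3-dihydro-4H-chromen-4-one | COc1ccc([C@]2(O)COc3cc(O)cc(O)c3C2=O)c(OC)c1CC=C(C)C | target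

**Totals**
Total step count: 6. Longest linear sequence: 6 steps (1 → 4 → 5 → 9 → 10 → 12 → 18); 2, 6 and 13 are bought.

**Three steps most likely to fail**

Step 6 (one-flask acylation, ring A and ring C closure). Possible failures:
- the hindered ester acylates the dianion slowly, or the dianion attacks the epoxide instead;
- methoxide opens the epoxide before the Claisen cyclisation;
- the triketo ester cyclises in the aldol rather than the Claisen mode;
- the phenoxide attacks 5-exo instead of 6-endo;
- the product α-ketol rearranges on prolonged heating in base.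

Fallback: the epoxide is taken out of the base-heavy stages and the two rings are closed separately. It sets out from diol 10 and comes back at target 18. 2,2-Dimethoxypropane with PPTS gives the acetonide methyl (4S)-4-aryl-2,2-dimethyl-1,3-dioxolane-4-carboxylate F1. Acylation of dianion 14 with F1 and buffered work-up gives the isolable acetonide acylpyrone F2. Mg(OMe)2 in MeOH takes F2 through the open-chain acetonide triketo ester F3 to the acetonide-protected acylphloroglucinol F4, which has ring A only. PPTS in aqueous MeOH frees the pentaol F5. PPh3/DIAD at high dilution then closes ring C by intramolecular Mitsunobu etherification of the primary alcohol with an ortho phenol, giving 18 with C-3 untouched.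

Step 4 (chemoselective, enantioselective dihydroxylation). Permanganate may also touch the prenyl alkene or the electron-rich arene. The published catalyst class is known for α-aryl acrylates, but the ee with a methyl ester and an ortho-methoxy aryl group is untested, and the diol may need recrystallisation.

Fallback: resolution instead of asymmetric catalysis. It sets out from acrylate 9 and comes back at epoxide 12. t-BuOOLi in THF (nucleophilic Weitz–Scheffer-type epoxidation, which ignores the prenyl alkene) gives the racemic epoxide F6. Preparative chromatography on a chiral stationary phase delivers 12 and leaves the (R)-enantiomer F7 behind. This also bypasses step 5.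

Step 2 (aromatic bromination next to a prenyl group). NBS may attack the trisubstituted alkene (allylic bromide or bromonium products) in competition with the ring.

Fallback: both bromines are put on before any alkene is present. It sets out from 1 and comes back at 5. Lithiation as in step 1 gives 3, which is quenched with 1,2-dibromoethane to give 2-bromo-1,3-dimethoxybenzene F8. NBS in MeCN brominates para to a methoxy group to give 1,3-dibromo-2,4-dimethoxybenzene F9. n-BuLi at −78 °C exchanges selectively the bromine flanked by two methoxy groups, giving (3-bromo-2,6-dimethoxyphenyl)lithium F10, which prenyl bromide 2 alkylates to 5.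

**Further compounds**
F1 | step 6 | methyl (4S)-4-[2,4-dimethoxy-3-(3-methylbut-2-en-1-yl)phenyl]-2,2-dimethyl-1,3-dioxolane-4-carboxylate | COc1ccc([C@@]2(OC(C)(C)OC2)C(=O)OC)c(OC)c1CC=C(C)C
F2 | step 6 | 6-{2-[(4S)-4-[2,4-dimethoxy-3-(3-methylbut-2-en-1-yl)phenyl]-2,2-dimethyl-1,3-dioxolan-4-yl]-2-oxoethyl}-4-hydroxy-2H-pyran-2-one | COc1ccc([C@@]2(OC(C)(C)OC2)C(=O)CC3=CC(O)=CC(=O)O3)c(OC)c1CC=C(C)C
F3 | step 6 | methyl 7-[(4S)-4-[2,4-dimethoxy-3-(3-methylbut-2-en-1-yl)phenyl]-2,2-dimethyl-1,3-dioxolan-4-yl]-3,5,7-trioxoheptanoate | COc1ccc([C@@]2(OC(C)(C)OC2)C(=O)CC(=O)CC(=O)CC(=O)OC)c(OC)c1CC=C(C)C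
F4 | step 6 | [(4S)-4-[2,4-dimethoxy-3-(3-methylbut-2-en-1-yl)phenyl]-2,2-dimethyl-1,3-dioxolan-4-yl](2,4,6-trihydroxyphenyl)methanone | COc1ccc([C@@]2(OC(C)(C)OC2)C(=O)c3c(O)cc(O)cc3O)c(OC)c1CC=C(C)C
F5 | step 6 | (2S)-2-[2,4-dimethoxy-3-(3-methylbut-2-en-1-yl)phenyl]-2,3-dihydroxy-1-(2,4,6-trihydroxyphenyl)propan-1-one | COc1ccc([C@](O)(CO)C(=O)c2c(O)cc(O)cc2O)c(OC)c1CC=C(C)C
F6 | step 4 | racemic methyl 2-[2,4-dimethoxy-3-(3-methylbut-2-en-1-yl)phenyl]oxirane-2-carboxylate | COC(=O)C1(CO1)c1ccc(OC)c(CC=C(C)C)c1OC
F7 | step 4 | methyl (2R)-2-[2,4-dimethoxy-3-(3-methylbut-2-en-1-yl)phenyl]oxirane-2-carboxylate | COc1ccc([C@@]2(CO2)C(=O)OC)c(OC)c1CC=C(C)C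
F8 | step 2 | 2-bromo-1,3-dimethoxybenzene | COc1cccc(OC)c1Br
F9 | step 2 | 1,3-dibromo-2,4-dimethoxybenzene | COc1ccc(Br)c(OC)c1Br
F10 | step 2 | (3-bromo-2,6-dimethoxyphenyl)lithium | COc1ccc(Br)c(OC)c1[Li]
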